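## Structural features

Agecorynin G is a flavone: a benzo ring A fused to a pyran-4-one ring C (O1, C2–C4, C4a, C8a), with aryl ring B attached through the C2–C1' bond. Ring A carries methoxy groups on C5, C6 and C7 and hydrogen on C8. Ring B carries oxygen on four neighbouring carbons: methoxy on C2', C4' and C5', the only free hydroxyl on C3', and hydrogen only on C6'. There is no stereocentre, so the whole problem is regiochemistry and telling one oxygen apart from six others. The fragile points are:
- the C5 methyl ether, peri to the C4 carbonyl and easily lost to Lewis acids or halide acids;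
- the pyranone, a vinylogous ester that nucleophiles open at C2;
- the C2=C3 bond under reducing conditions;
- the electron-rich ring B phenol, which over-oxidises to a quinone.

The real difficulty is ring B: the free hydroxyl sits between two methoxy groups, so selective methylation or demethylation of a simpler arene offers no handle. The key step uses the para relationship of the oxygens on C2' and C5', with the chromone on C1' and hydrogen on C6'. That is the substitution pattern of a carbene-complex benzannulation in which C2' comes from CO, C5' is a methoxycarbene carbon, C1'/C6' are a terminal alkyne and C3'/C4' are a dioxygenated vinyl group.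

## Logic of the disconnections

19 ⇒ 18. The bond cut is O–CH2Ph on O3'. The single free hydroxyl must stay masked until the last methylation is done, and a benzyl ether is the one mask that six methyl ethers do not interfere with. The forward step must cleave a benzylic C–O bond without reducing C2=C3 or the C4 carbonyl.

18 ⇒ 17. The bond cut is O–CH3 on C2'. A benzannulation that passes through a ketene always leaves the CO-derived carbon as a free phenol, so this methyl group has to be the last one put on ring B. 17 has exactly one hydroxyl, so no selectivity is needed; the base only has to leave the pyranone closed.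

17 ⇒ 9 + 15 (through 16). The bonds cut are C5'–C6', C1'–C2' and C2'–C3'. Ring B disappears completely: what remains is an alkyne holding rings A and C, a three-carbon carbene ligand and one carbonyl ligand of chromium. The four ring B oxygens arrive already labelled as hydroxyl, benzyl ether and two methyl ethers. The forward step needs regioselective alkyne insertion, tolerance of a conjugated acceptor alkyne, and release of 17 from 16 without oxidation to a quinone.

15 ⇒ 14. The cut is between the two alkyne carbons (one-carbon homologation of an aldehyde). An aldehyde on C2 is the oxidation level that the chromone closure can deliver directly. The forward step needs a basic homologation mild enough for the pyranone.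

14 ⇒ 11 (through 12 and 13). The bonds cut are O1–C2 and C2–C3. Ring C falls apart into an o-hydroxyacetophenone and a two-carbon α,α-dialkoxy ester whose acetal carbon is the future aldehyde. The gain is that no reduction–oxidation adjustment is needed at C2. The forward sequence needs C-acylation of the methyl ketone beside a free phenol, then acid to close, dehydrate and unmask without touching the C5 methyl ether.

11 ⇒ 10. The bond cut is aryl–acetyl (C4a–C4). The hydroxyl directs ortho and the two ortho positions of 10 are equivalent by symmetry, so only mono-acylation without demethylation is required.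

9 ⇒ 5 + 6 (through 7 and 8). The bonds cut are Cr=C and the carbene O–CH3. Acylating a carbonylmetalate dianion avoids a 1,2-dialkoxyvinyllithium, which could not be generated regioselectively. The forward step needs strict exclusion of air and acylation faster than electron transfer.

5 ⇒ 4. The bond cut is C–Cl; this is activation of the acid only. The forward step must not expose the enol ether to strong acid for long.

4 ⇒ 3. The bond cut is the ester O–CH3. The forward saponification must attack the carbonyl and not the β-carbon.

3 ⇒ 2. The bond cut is the enol O–CH2Ph. The forward step needs O-alkylation over C-alkylation and the Z geometry.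

2 ⇒ 1. The bond cut is between the α-carbon and the formyl carbon. A formate ester serves as the one-carbon unit, and the product is taken out of the equilibrium as its sodium salt.

## Other disconnections considered

Alternative 1: The cut runs through C6'–C1' and C3'–C2'. Ring B would come from a [4+2] addition of the symmetric furan A2 (3,4-dimethoxyfuran) to the bromoalkyne A1 (2-(bromoethynyl)-5,6,7-trimethoxy-4H-chromen-4-one, one halogenation away from 15). A Lewis acid in the same pot would then open the oxygen bridge. Ionisation at C6' is the favoured direction, because that cation is stabilised by the C4'=C5' enol ether and is not conjugated to the chromone-bearing carbon. Loss of the C3' proton would give A3 (2-(2-bromo-3-hydroxy-4,5-dimethoxyphenyl)-5,6,7-trimethoxy-4H-chromen-4-one).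
- In its favour: the free hydroxyl appears on C3' with no protecting group, which is better than the chosen plan. The symmetric diene removes any regiochemical question in the cycloaddition. No stoichiometric transition metal is used, which is also better. The ring A/C arm up to 15 is shared, so that part is equal.
- Against it: C2' ends as a bromide. Turning C–Br into C–OMe between the chromone and a free phenol needs copper- or palladium-mediated alkoxylation with alkoxide, which is what the pyranone tolerates least. The phenol would probably need a temporary mask after all. A2 is not a shelf compound. The cycloaddition of an electron-rich furan to a moderately activated haloalkyne is reversible, and the bridge opening has only an electronic bias between its two directions.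
- Comparison: on structure, both plans build ring B onto the same alkyne, but the chosen plan sets all four oxygens in one event, whereas this one leaves the most hindered C–O bond for last. On mechanism, a pericyclic and cationic sequence replaces a metal template. On step economy, the count is expected to be similar with no clear saving.

Alternative 2: The cut is C8–C8a and C5–C4a, so ring A is grown onto a finished 2-arylpyranone. A palladium-catalysed Stille coupling would join A4 (racemic 4-chloro-2,3-dimethoxycyclobut-2-en-1-one) to A5 (2-[3-(benzyloxy)-2,4,5-trimethoxyphenyl]-6-(tributylstannyl)-4H-pyran-4-one). Heating would open the four-membered ring (4π) to a dienylketene, which closes (6π) onto pyranone C5 and tautomerises to A6 (2-[3-(benzyloxy)-2,4,5-trimethoxyphenyl]-5-hydroxy-6,7-dimethoxy-4H-chromen-4-one).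
- In its favour: the ring A regiochemistry is fixed by connectivity and not by an insertion selectivity, which is better than the chosen plan. The ring-forming event is the same dienylketene electrocyclisation but without stoichiometric chromium, which is better apart from the tin waste. The number of steps after the key step is equal (one methylation, one hydrogenolysis).
- Against it: the effort goes into ring A, which the chosen plan gets from 10 in one acylation. The difficult, fully differentiated ring B must be carried ready-made inside A5. Neither that arene nor the stannylated pyranone is simple, and A4 is a sensitive building block. The phenol appears on C5, where it is hydrogen-bonded to the C4 carbonyl and methylates sluggishly.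
- Comparison: the mechanism is sound and the regiocontrol superior, but the structural problem of the target is not addressed by the key step, so the overall step count is expected to be worse.

Alternative 3: The cut is C8a–O1, C4a–C4 and O1–C2, so ring C comes from an aryne and an arylpropiolic acid. Fluoride would release the aryne from A7 (3,4,5-trimethoxy-2-(trimethylsilyl)phenyl trifluoromethanesulfonate). The carboxylate of A8 (3-[3-(benzyloxy)-2,4,5-trimethoxyphenyl]prop-2-ynoic acid) adds through oxygen at the aryne carbon remote from the methoxy groups. The aryl anion then attacks the acyl carbon, and the resulting o-acylphenoxide closes 6-endo onto the ynone to give A9 (3'-O-benzyl agecorynin G, identical with 18).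
- In its favour: it is the most convergent plan and lands one hydrogenolysis from the target, which is better than the chosen plan's two steps after the key step. The key step is free of transition metals, which is better. The regiochemistry rests on the established preference of nucleophiles for the aryne carbon meta to a flanking methoxy group, which is equal to or better than the steric control of the chosen insertion.
- Against it: ring B must again be made by arene chemistry with four differentiated oxygens, then alkynylated and carboxylated. Acyl transfer through a four-membered transition state competes with simple protonation to an aryl ester. The new C–C bond forms at an aryne carbon flanked by a methoxy group and an aryloxy group. A7 needs about three steps from 10.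
- Comparison: the end game is shorter, but the total is probably similar or longer, because the differentiation of ring B is moved into precursor synthesis instead of being solved by the key step.

Key step: step 9

Assumptions (remarks on the chemistry):
- The vinyl group of 9 is taken as Z, with benzyloxy trans to the carbene carbon and cis to the vinyl methoxy group. This is the geometry expected from O-alkylation of the formyl ester enolate; a minor E isomer would be removed at the stage of 3 and, because C3' becomes aromatic, would lead to the same 17.
- The connectivity of 9, 15 and 17 was checked atom by atom against the benzannulation and needs no change. What is changed is the approach to 15 (the aldehyde level is brought in with ring C) and the release of 17 from chromium without a strong oxidant.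
- 16 is an η6-arene complex. Its SMILES shows the arene and the Cr(CO)3 fragment side by side because the η6 bond cannot be drawn in SMILES.

## Route

Step 1
Reactants: 1 methyl methoxyacetate
Product: 2 sodium enolate of methyl 2-formyl-2-methoxyacetate (sodium 2,3-dimethoxy-3-oxoprop-1-en-1-olate; delocalised anion without fixed C=C geometry)
Conditions: HCO2Me (3 equiv), NaH (1.1 equiv), cat. MeOH, Et2O, 0 °C → rt; filter, wash with Et2O
Reagents that add atoms: methyl formate, COC=O; NaH (sodium hydride), [Na+].[H-]
Why: Crossed Claisen condensation (C-formylation); methyl formate has no α-hydrogen and is the more electrophilic ester, and the product leaves the equilibrium as its insoluble sodium enolate, which is filtered off free of methoxide.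

Step 2
Reactants: 2 sodium enolate of methyl 2-formyl-2-methoxyacetate
Product: 3 methyl (Z)-3-(benzyloxy)-2-methoxyprop-2-enoate
Conditions: BnBr (1.1 equiv), DMF, 0 °C → rt
Reagents that add atoms: benzyl bromide, BrCc1ccccc1
Why: Williamson-type O-alkylation of the formyl ester enolate in a dipolar aprotic solvent; C-alkylation would have to build a fully substituted carbon bearing OMe and is disfavoured, and the push–pull enol ether is expected mainly as the Z isomer (benzyloxy trans to the ester), as is usual for β-alkoxyacrylates made this way.

Step 3
Reactants: 3 methyl (Z)-3-(benzyloxy)-2-methoxyprop-2-enoate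
Product: 4 (Z)-3-(benzyloxy)-2-methoxyprop-2-enoic acid
Conditions: LiOH·H2O, THF/H2O 3:1, 0 °C → rt; then 1 M HCl to pH 3, 0 °C
Reagents that add atoms: LiOH (lithium hydroxide), [Li+].[OH-]
Why: Ester saponification; hydroxide attacks the ester carbonyl faster than the donor-substituted β-carbon, and the vinylogous carbonate should survive brief acidification to pH 3 in the cold.

Step 4
Reactants: 4 (Z)-3-(benzyloxy)-2-methoxyprop-2-enoic acid
Product: 5 (Z)-3-(benzyloxy)-2-methoxyprop-2-enoyl chloride
Conditions: (COCl)2 (1.2 equiv), cat. DMF, CH2Cl2, 0 °C → rt; evaporate, use crude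
Reagents that add atoms: oxalyl chloride, ClC(=O)C(Cl)=O
Why: Acid chloride formation through the Vilsmeier-type chloroiminium catalyst; there is no α-hydrogen, so no ketene can form, β-alkoxyacryloyl chlorides are a known and usable class, and all by-products are volatile so the crude chloride can go straight into the organometallic step.

Step 5
Reactants: 6 chromium hexacarbonyl; 5 (Z)-3-(benzyloxy)-2-methoxyprop-2-enoyl chloride
Product: 9 pentacarbonyl{[(Z)-2-(benzyloxy)-1-methoxyethenyl](methoxy)carbene}chromium, via dipotassium pentacarbonylchromate 7 (not isolated), via potassium acylchromate 8 (not isolated)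
Conditions: Cr(CO)6, C8K (2.1 equiv), THF, −78 °C → rt; 5, −78 → 0 °C; then Me3OBF4, CH2Cl2, 0 °C; argon throughout
Reagents that add atoms: trimethyloxonium tetrafluoroborate (Me3OBF4), C[O+](C)C.F[B-](F)(F)F
Why: Acylation of the pentacarbonylchromate dianion by an acid chloride gives the acylchromate, and hard O-methylation with the oxonium salt gives the methoxycarbene complex; this is the established acid-chloride entry to alkoxycarbene complexes and avoids a vinyllithium that could not be made regioselectively.

Step 6
Reactants: 10 3,4,5-trimethoxyphenol
Product: 11 1-(6-hydroxy-2,3,4-trimethoxyphenyl)ethan-1-one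
Conditions: AcOH, BF3·OEt2 (3 equiv), 90 °C; then H2O
Reagents that add atoms: acetic acid, CC(=O)O
Why: Friedel–Crafts acylation directed ortho by the free hydroxyl (possibly through O-acetylation and Fries shift); the two ortho positions are equivalent by symmetry and the difluoroboron chelate of the product prevents a second acylation.

Step 7
Reactants: 11 1-(6-hydroxy-2,3,4-trimethoxyphenyl)ethan-1-one
Product: 14 5,6,7-trimethoxy-4-oxo-4H-chromene-2-carbaldehyde, via diketone 12 (not isolated), via diethyl acetal 13 (not isolated)
Conditions: NaH (3.5 equiv), (EtO)2CHCO2Et (1.5 equiv), THF, reflux; then 2 M H2SO4, AcOH, 60 °C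
Reagents that add atoms: ethyl diethoxyacetate, CCOC(OCC)C(=O)OCC
Why: Claisen condensation of the acetophenone dianion with a non-enolisable α,α-dialkoxy ester, then acid-mediated cyclodehydration of the o-hydroxyaryl 1,3-diketone (the classical chromone closure) and acetal hydrolysis in the same medium; sulfuric acid offers no nucleophilic counter-ion, which protects the C5 methyl ether.

Step 8
Reactants: 14 5,6,7-trimethoxy-4-oxo-4H-chromene-2-carbaldehyde
Product: 15 2-ethynyl-5,6,7-trimethoxy-4H-chromen-4-one
Conditions: MeC(O)C(N2)P(O)(OMe)2 (1.3 equiv), K2CO3 (2 equiv), MeOH/THF, 0 °C → rt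
Reagents that add atoms: dimethyl (1-diazo-2-oxopropyl)phosphonate, CC(=O)C(=[N+]=[N-])P(=O)(OC)OC
Why: Ohira–Bestmann homologation (Seyferth–Gilbert type): methanolysis frees the diazomethylphosphonate anion, a Horner–Wadsworth–Emmons-type olefination gives a diazoalkene, and loss of N2 with a 1,2-hydrogen shift gives the terminal alkyne; carbonate in methanol at low temperature is the mildest basic medium for a nucleophile-sensitive pyranone.

Step 9
Reactants: 9 pentacarbonyl{[(Z)-2-(benzyloxy)-1-methoxyethenyl](methoxy)carbene}chromium; 15 2-ethynyl-5,6,7-trimethoxy-4H-chromen-4-one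
Product: 17 2-[3-(benzyloxy)-2-hydroxy-4,5-dimethoxyphenyl]-5,6,7-trimethoxy-4H-chromen-4-one, via tricarbonylchromium arene complex 16 (not isolated)
Conditions: 9 (1.5 equiv), THF (degassed, 0.05 M), 55 °C, argon; then air, MeCN, daylight, rt
Reagents that add atoms: none
Why: This is a Dötz benzannulation of an alkenyl(methoxy)carbene chromium complex with a terminal alkyne, a known reaction type applied here to a conjugated acceptor alkyne. Thermal loss of one cis CO from 9 opens a site for 15; the alkyne inserts into the Cr=C bond (C5'–C6'), CO inserts to give a chromium-bound dienylketene (C1'–C2'), and the ketene carbon closes onto the benzyloxy-bearing vinyl carbon (C2'–C3'). Ring B is therefore closed by a 6π electrocyclisation on the metal template, and enolisation of the cyclohexadienone gives the C2' phenol as its Cr(CO)3 complex 16. No stereocentre is created; the Z geometry of 9 matters only because it puts hydrogen, not benzyloxy, on the inside of the closing triene. The selectivity needed is the regiochemistry of insertion: the substituted alkyne carbon must end next to the CO-derived carbon, which is secured sterically because the chromonyl group avoids the substituents on the carbene carbon and the alkyne hydrogen takes that place. Five-membered-ring products, the usual competitors, are least important for alkenyl complexes in THF. Release of 17 with air and light, in place of a strong oxidant such as (NH4)2Ce(NO3)6, should keep the electron-rich p-methoxyphenol from going on to a quinone.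

Step 10
Reactants: 17 2-[3-(benzyloxy)-2-hydroxy-4,5-dimethoxyphenyl]-5,6,7-trimethoxy-4H-chromen-4-one
Product: 18 2-[3-(benzyloxy)-2,4,5-trimethoxyphenyl]-5,6,7-trimethoxy-4H-chromen-4-one
Conditions: MeI, K2CO3, acetone, 50 °C
Reagents that add atoms: iodomethane, CI
Why: Williamson methylation of the only free phenol; K2CO3 in acetone is too weak a nucleophile to open the pyranone, and the benzyl ether keeps O3' out of play.

Step 11
Reactants: 18 2-[3-(benzyloxy)-2,4,5-trimethoxyphenyl]-5,6,7-trimethoxy-4H-chromen-4-one
Product: 19 agecorynin G, 2-(3-hydroxy-2,4,5-trimethoxyphenyl)-5,6,7-trimethoxy-4H-chromen-4-one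
Conditions: H2 (1 atm), 10% Pd/C, EtOAc/MeOH, rt
Reagents that add atoms: none
Why: Hydrogenolysis of an aryl benzyl ether on palladium; at one atmosphere and room temperature the benzylic C–O bond should be cleaved well before the flavone C2=C3 bond or C4 carbonyl is reduced, and the reaction is stopped at full conversion of 18.

## Compound list

1 | methyl methoxyacetate | COCC(=O)OC | starting material
2 | sodium enolate of methyl 2-formyl-2-methoxyacetate (sodium 2,3-dimethoxy-3-oxoprop-1-en-1-olate) | COC(=O)C(OC)=C[O-].[Na+] | intermediate
3 | methyl (Z)-3-(benzyloxy)-2-methoxyprop-2-enoate | COC(=O)/C(OC)=C/OCc1ccccc1 | intermediate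
4 | (Z)-3-(benzyloxy)-2-methoxyprop-2-enoic acid | OC(=O)/C(OC)=C/OCc1ccccc1 | intermediate
5 | (Z)-3-(benzyloxy)-2-methoxyprop-2-enoyl chloride | ClC(=O)/C(OC)=C/OCc1ccccc1 | intermediate
6 | chromium hexacarbonyl, Cr(CO)6 | O=C=[Cr](=C=O)(=C=O)(=C=O)(=C=O)=C=O | starting material
7 | dipotassium pentacarbonylchromate, K2Cr(CO)5 | [K+].[K+].O=C=[Cr-2](=C=O)(=C=O)(=C=O)=C=O | intermediate
8 | potassium pentacarbonyl[(Z)-3-(benzyloxy)-2-methoxyprop-2-enoyl]chromate | [K+].O=C(/C(OC)=C/OCc1ccccc1)[Cr-](=C=O)(=C=O)(=C=O)(=C=O)=C=O | intermediate
9 | pentacarbonyl{[(Z)-2-(benzyloxy)-1-methoxyethenyl](methoxy)carbene}chromium | COC(=[Cr](=C=O)(=C=O)(=C=O)(=C=O)=C=O)/C(OC)=C/OCc1ccccc1 | intermediate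
10 | 3,4,5-trimethoxyphenol | COc1cc(O)cc(OC)c1OC | starting material
11 | 1-(6-hydroxy-2,3,4-trimethoxyphenyl)ethan-1-one | CC(=O)c1c(O)cc(OC)c(OC)c1OC | intermediate
12 | 4,4-diethoxy-1-(6-hydroxy-2,3,4-trimethoxyphenyl)butane-1,3-dione | CCOC(OCC)C(=O)CC(=O)c1c(O)cc(OC)c(OC)c1OC | intermediate
13 | 2-(diethoxymethyl)-5,6,7-trimethoxy-4H-chromen-4-one | CCOC(OCC)c1cc(=O)c2c(OC)c(OC)c(OC)cc2o1 | intermediate
14 | 5,6,7-trimethoxy-4-oxo-4H-chromene-2-carbaldehyde | O=Cc1cc(=O)c2c(OC)c(OC)c(OC)cc2o1 | intermediate
15 | 2-ethynyl-5,6,7-trimethoxy-4H-chromen-4-one | C#Cc1cc(=O)c2c(OC)c(OC)c(OC)cc2o1 | intermediate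
16 | tricarbonyl(η6-arene)chromium complex of 17, chromium on ring B (η6 bond not drawn) | COc1cc2oc(-c3cc(OC)c(OC)c(OCc4ccccc4)c3O)cc(=O)c2c(OC)c1OC.O=C=[Cr](=C=O)=C=O | intermediate
17 | 2-[3-(benzyloxy)-2-hydroxy-4,5-dimethoxyphenyl]-5,6,7-trimethoxy-4H-chromen-4-one | COc1cc2oc(-c3cc(OC)c(OC)c(OCc4ccccc4)c3O)cc(=O)c2c(OC)c1OC | intermediate
18 | 2-[3-(benzyloxy)-2,4,5-trimethoxyphenyl]-5,6,7-trimethoxy-4H-chromen-4-one | COc1cc(-c2cc(=O)c3c(OC)c(OC)c(OC)cc3o2)c(OC)c(OCc2ccccc2)c1OC | intermediate
19 | agecorynin G | COc1cc(-c2cc(=O)c3c(OC)c(OC)c(OC)cc3o2)c(OC)c(O)c1OC | target

## Step count and risk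

Total: 11 steps. Longest linear sequence: 8 steps (steps 1–5, then 9, 10, 11). The alkyne arm (steps 6–8) is three steps and joins at step 9.

**Step 9 (key step).** The most likely failure is slow alkyne insertion. The conjugated, electron-poor alkyne binds the unsaturated chromium intermediate less readily than a simple alkyne, so thermal decay of the donor-rich carbene complex, or its diversion to five-membered-ring products, can compete with benzannulation. Over-oxidation of the p-methoxyphenol during decomplexation is a second risk.
Fallback, from 9 and 11, returning at 18: 9 is heated with 3,3-diethoxyprop-1-yne (THF, 55 °C; then air). This is a non-conjugated terminal alkyne of the class for which the benzannulation is best established, and it should give 2-(benzyloxy)-6-(diethoxymethyl)-3,4-dimethoxyphenol F1. Methylation (MeI, K2CO3, acetone) should give 3-(benzyloxy)-1-(diethoxymethyl)-2,4,5-trimethoxybenzene F2, and dilute acid (1 M HCl, THF, rt) should give 3-(benzyloxy)-2,4,5-trimethoxybenzaldehyde F3. Claisen–Schmidt condensation of this aldehyde with 11 (KOH, EtOH, rt) should give (E)-3-[3-(benzyloxy)-2,4,5-trimethoxyphenyl]-1-(6-hydroxy-2,3,4-trimethoxyphenyl)prop-2-en-1-one F4. Oxidative cyclisation of the 2'-hydroxychalcone (cat. I2, DMSO, 120 °C) should close ring C to 18.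

**Step 5.** The most likely failure is electron transfer from the strongly reducing dianion to the acid chloride instead of acylation at chromium. Decomposition of the donor-substituted acylchromate before or during O-methylation is a second risk, and traces of air destroy 7.
Fallback, from 11, returning at 18 without chromium chemistry: purchased 2,6-dimethoxyphenol F5 is benzylated (BnBr, K2CO3, DMF) to 2-(benzyloxy)-1,3-dimethoxybenzene F6. Vilsmeier–Haack formylation para to a methoxy group (POCl3, DMF, 80 °C) should give 3-(benzyloxy)-2,4-dimethoxybenzaldehyde F7. Bromination at the position activated by two methoxy groups (NBS, MeCN, rt) should give 3-(benzyloxy)-5-bromo-2,4-dimethoxybenzaldehyde F8. Ullmann-type methoxylation (NaOMe, cat. CuBr, MeOH/DMF, 100 °C) should give 3-(benzyloxy)-2,4,5-trimethoxybenzaldehyde F3. This aldehyde is condensed with 11 to the chalcone F4 and cyclised to 18 as in the fallback for step 9.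

**Step 8.** The most likely failure is attack of methoxide on the pyranone C2 or conjugate addition of methanol to the newly formed acceptor alkyne. Dipolar cycloaddition of the diazo reagent to that alkyne is a further risk.
Fallback, from 14, returning at 15 without alkoxide: dibromoolefination (CBr4, PPh3, CH2Cl2, 0 °C; first stage of the Corey–Fuchs sequence) should give 2-(2,2-dibromoethenyl)-5,6,7-trimethoxy-4H-chromen-4-one F9. Palladium-catalysed removal of the less hindered bromine (Bu3SnH, cat. Pd(PPh3)4, toluene, rt) should give 2-[(Z)-2-bromoethenyl]-5,6,7-trimethoxy-4H-chromen-4-one F10. Anti elimination with fluoride (Bu4NF·3H2O, DMF, rt to 60 °C) should give 15.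

**Step 7.** The most likely failure is incomplete C-acylation, because the dialkoxyacetate is less electrophilic than an oxalate. Loss of the C5 methyl group or slow acetal cleavage during the hot acid stage is the second risk.
Fallback, from 11, returning at 14: oxalate chromone synthesis ((CO2Et)2, NaOEt, EtOH, reflux; then HCl, EtOH) should give ethyl 5,6,7-trimethoxy-4-oxo-4H-chromene-2-carboxylate F11. Selective ester reduction (NaBH4, MeOH/THF, 0 °C) should give 2-(hydroxymethyl)-5,6,7-trimethoxy-4H-chromen-4-one F12, and oxidation (MnO2, CH2Cl2, rt) should give 14.

**Step 2.** The most likely failure is competing C-benzylation by the soft benzylic electrophile. Formation of an E/Z mixture would lower the yield of usable 3.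
Fallback, from 2, returning at 3: O-methylation with the hard electrophile Me2SO4 (DMF, rt) should give methyl (Z)-2,3-dimethoxyprop-2-enoate F13. Acid-catalysed addition–elimination exchange with benzyl alcohol (BnOH, cat. pyridinium p-toluenesulfonate, toluene, 110 °C, distilling off MeOH) should give 3; any transesterified benzyl ester is saponified to the same acid 4 in step 3.

## Further compounds

F1 | step 9 | 2-(benzyloxy)-6-(diethoxymethyl)-3,4-dimethoxyphenol | CCOC(OCC)c1cc(OC)c(OC)c(OCc2ccccc2)c1O
F2 | step 9 | 3-(benzyloxy)-1-(diethoxymethyl)-2,4,5-trimethoxybenzene | CCOC(OCC)c1cc(OC)c(OC)c(OCc2ccccc2)c1OC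
F3 | step 9 | 3-(benzyloxy)-2,4,5-trimethoxybenzaldehyde | O=Cc1cc(OC)c(OC)c(OCc2ccccc2)c1OC
F4 | step 9 | (E)-3-[3-(benzyloxy)-2,4,5-trimethoxyphenyl]-1-(6-hydroxy-2,3,4-trimethoxyphenyl)prop-2-en-1-one | COc1cc(O)c(C(=O)/C=C/c2cc(OC)c(OC)c(OCc3ccccc3)c2OC)c(OC)c1OC
F5 | step 5 | 2,6-dimethoxyphenol (purchased) | COc1cccc(OC)c1O
F6 | step 5 | 2-(benzyloxy)-1,3-dimethoxybenzene | COc1cccc(OC)c1OCc1ccccc1
F7 | step 5 | 3-(benzyloxy)-2,4-dimethoxybenzaldehyde | O=Cc1ccc(OC)c(OCc2ccccc2)c1OC
F8 | step 5 | 3-(benzyloxy)-5-bromo-2,4-dimethoxybenzaldehyde | O=Cc1cc(Br)c(OC)c(OCc2ccccc2)c1OC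
F9 | step 8 | 2-(2,2-dibromoethenyl)-5,6,7-trimethoxy-4H-chromen-4-one | BrC(Br)=Cc1cc(=O)c2c(OC)c(OC)c(OC)cc2o1
F10 | step 8 | 2-[(Z)-2-bromoethenyl]-5,6,7-trimethoxy-4H-chromen-4-one | Br/C=C\c1cc(=O)c2c(OC)c(OC)c(OC)cc2o1
F11 | step 7 | ethyl 5,6,7-trimethoxy-4-oxo-4H-chromene-2-carboxylate | CCOC(=O)c1cc(=O)c2c(OC)c(OC)c(OC)cc2o1
F12 | step 7 | 2-(hydroxymethyl)-5,6,7-trimethoxy-4H-chromen-4-one | OCc1cc(=O)c2c(OC)c(OC)c(OC)cc2o1
F13 | step 2 | methyl (Z)-2,3-dimethoxyprop-2-enoate | COC(=O)/C(OC)=C/OC
A1 | alternative 1 | 2-(bromoethynyl)-5,6,7-trimethoxy-4H-chromen-4-one | BrC#Cc1cc(=O)c2c(OC)c(OC)c(OC)cc2o1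
A2 | alternative 1 | 3,4-dimethoxyfuran | COc1cocc1OC
A3 | alternative 1 | 2-(2-bromo-3-hydroxy-4,5-dimethoxyphenyl)-5,6,7-trimethoxy-4H-chromen-4-one | COc1cc2oc(-c3cc(OC)c(OC)c(O)c3Br)cc(=O)c2c(OC)c1OC
A4 | alternative 2 | 4-chloro-2,3-dimethoxycyclobut-2-en-1-one (racemic) | COC1=C(OC)C(Cl)C1=O
A5 | alternative 2 | 2-[3-(benzyloxy)-2,4,5-trimethoxyphenyl]-6-(tributylstannyl)-4H-pyran-4-one | CCCC[Sn](CCCC)(CCCC)c1cc(=O)cc(-c2cc(OC)c(OC)c(OCc3ccccc3)c2OC)o1
A6 | alternative 2 | 2-[3-(benzyloxy)-2,4,5-trimethoxyphenyl]-5-hydroxy-6,7-dimethoxy-4H-chromen-4-one | COc1cc2oc(-c3cc(OC)c(OC)c(OCc4ccccc4)c3OC)cc(=O)c2c(O)c1OC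
A7 | alternative 3 | 3,4,5-trimethoxy-2-(trimethylsilyl)phenyl trifluoromethanesulfonate | COc1cc(OS(=O)(=O)C(F)(F)F)c([Si](C)(C)C)c(OC)c1OC
A8 | alternative 3 | 3-[3-(benzyloxy)-2,4,5-trimethoxyphenyl]prop-2-ynoic acid | OC(=O)C#Cc1cc(OC)c(OC)c(OCc2ccccc2)c1OC
A9 | alternative 3 | 3'-O-benzyl agecorynin G (identical with 18) | COc1cc(-c2cc(=O)c3c(OC)c(OC)c(OC)cc3o2)c(OC)c(OCc2ccccc2)c1OC
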